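The numbers in the tables were computed for an exercise.

- Charged catalyst is the wrong number to put into this flask's rate, since the decay constants of the earlier runs do not follow it.

all flasks: gas 92 mM (held)
- theta: left-handed substrate 1 M; right-handed substrate 1 M; free catalyst 14 mM; impurity 3.3 mM; run made earlier
- alpha: left-handed substrate 1 M; right-handed substrate 1 M; free catalyst 22 mM; impurity 3.3 mM; run made earlier
- eta: left-handed substrate 1 M; right-handed substrate 1 M; free catalyst 10 mM; impurity 6.6 mM; run made earlier
- flask: left-handed substrate 1.0 M; right-handed substrate 1.0 M; free catalyst 10 mM; impurity 3.3 mM; time 15 h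

| run | time / h | right-handed substrate / % | left-handed substrate / % | left-handed product / % |
|---|---|---|---|---|
| theta | 1.33 | 44.8 | 1.2 | 49.3 |
| theta | 2.50 | 38.1 | 0 | 49.9 |
| theta | 4.00 | 31.5 | 0 | 49.8 |
| theta | 6.00 | 23.7 | 0.8 | 50.3 |
| theta | 10.0 | 14.1 | 0.1 | 50.3 |
| theta | 20.0 | 4.2 | 0.2 | 49.8 |
| alpha | 3.00 | 29.4 | 0.2 | 49.5 |
| alpha | 6.00 | 14.6 | 0 | 49.9 |
| alpha | 10.0 | 6.2 | 0.5 | 49.9 |
| alpha | 12.0 | 4.0 | 0 | 49.3 |
| alpha | 15.0 | 1.9 | 0 | 50.3 |
| alpha | 20.0 | 0.5 | 0.1 | 50.5 |
| eta | 1.33 | 47.2 | 12.2 | 37.5 |
| eta | 2.50 | 45.3 | 3.6 | 46.3 |
| eta | 5.00 | 40.9 | 1.4 | 49.5 |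
| eta | 10.0 | 33.8 | 0 | 50.0 |
| eta | 20.0 | 21.6 | 0.2 | 50.2 |

(readings scatter by 0.5 percentage points)

- free catalyst is single-handed; left-handed substrate and right-handed substrate are mirror images of each other, charged as a racemate, each of them at the stated concentration
- at the start none of the gas is in solution

* whether the excess of right-handed substrate over left-handed substrate among what is left of the two reaches 95% by 15 h (yes / no)
* the highest excess of right-handed substrate over left-handed substrate among what is left of the two up to 15 h

- Read from each run's first sample onward, not from the charge, the right-handed substrate decays as a pseudo-first-order curve, with a constant of 0.127 /h in theta, 0.228 /h in alpha and 0.0419 /h in eta.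
- From the charge to theta's first reading, the right-handed substrate averages a slower 0.0826 /h.
- Theta and eta differ by a factor 3.03, closer to the 3.15 of charged catalyst minus charged impurity than to the 1.40 of charged catalyst.
- That difference is the working catalyst: theta has 10.7 mM, eta 3.40 mM and the flask 6.70 mM.
- Scaled on charged catalyst, eta's left-handed reading of 1.04 /h gives the flask 3.07 /h; impurity cuts this by a factor 0.670 to 2.06 /h.
- The gas starts out of solution, and these constants are read after the start, so the reckoning below leaves the slower start out.
- Theta scales the flask's right-handed constant to 0.0794 /h, a selectivity factor of 25.9.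
- My reckoning follows the ratio of the substrates, which falls with the difference of the constants: 95% comes at 1.85 h, and the time allowed spans 29.7 time constants, so the excess reaches >99.9%.
- The forecast says yes, with a top of 100% in a range of 98% to 100%, holding that “the rate follows catalyst minus impurity”.
- The flask gives yes, with a top of 100%; the excess passes 95% at 1.98 h, when right-handed substrate stands at 44.1% of the two charged.

    reagent + free catalyst + left-handed substrate → free catalyst + left-handed product (k = 1.20 /M²/s)
    reagent + free catalyst + right-handed substrate → free catalyst + right-handed product (k = 0.0400 /M²/s)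
    gas ⇌ reagent, rate k3*(csat - [reagent]) (kL = 0.00670 /s)
    2 reagent → self-condensation product (k = 0.00110 /M/s)
    free catalyst + impurity → spent catalyst (k = 0.570 /M/s)

- At 15.0 h free catalyst stands at 67.0% of its charge, matching the working share of 67.0%. Working catalyst maps the flask's 15 h onto 9.39 h of theta. Theta read 14.1% of right-handed substrate at 10.0 h, and the flask holds 14.7% of the two charged.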